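## Retrosynthetic overview
1. Kazinol D (18) is traced back to its constitutional isomer, the bis(prenyl ether) 13. The last step is one thermal, regiodivergent double aromatic Claisen rearrangement: ortho [3,3] on ring A gives the 1,1-dimethylallyl group, and [3,3]/[3,3] Claisen–Cope on ring B gives the para prenyl group.
2. 13 is cut at the ring A–CH2 bond, a B-alkyl Suzuki coupling of allylchroman 7 with bromophenol 10. There is no chalcone, no hydrogenation and no protecting group.
3. 7 comes from eugenol, which already holds ring B, its two differentiated oxygens and the whole C3 tether. 10 comes from 4-bromoresorcinol.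
4. Ring order: both benzene rings are bought. The only ring made is the dihydropyran (chroman) ring, closed first (step 1) by isoprene annulation of eugenol.

Assumption: the target SMILES has no stereocentre and no E/Z-stereogenic alkene, so kazinol D is achiral and "single enantiomer" needs no stereocontrol. The sp3 CH centres of the transient dienones 14, 16 and 17 are racemic and vanish on re-aromatisation.

Abbreviations: prenyl = 3-methylbut-2-en-1-yl; 1,1-dimethylallyl = 2-methylbut-3-en-2-yl. Chroman numbering is O1, C2, C3, C4, C4a, C5–C8, C8a. Ring A numbering is C1 (tether), C2 (OH), C4 (O), C5.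

## Route

Step 1
Reactants: 1 eugenol (4-allyl-2-methoxyphenol); 2 isoprene
Product: 4 6-allyl-8-methoxy-2,2-dimethylchroman, via 4-allyl-2-methoxy-6-prenylphenol 3 (not isolated)
Conditions: AgOTf (5 mol %), 1 (1.3 equiv), 2 (slow addition), ClCH2CH2Cl, rt, dark; NaOH wash removes excess 1
Reagents that add atoms: isoprene (2), C=CC(C)=C
Why: This is the classical phenol–isoprene chroman annulation (Friedel–Crafts prenylation, then Markovnikov hydroalkoxylation), in which the prenyl cation equivalent attacks the only free carbon ortho to the free OH (para is blocked by allyl, and eugenol is generally substituted here), the phenol O closes onto the tertiary cation of 3, the monosubstituted allyl alkene is too weakly basic to compete at rt, all atoms of 1 and 2 end up in 4, and no stereocentre forms.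

Step 2
Reactants: 4 6-allyl-8-methoxy-2,2-dimethylchroman
Product: 5 6-allyl-2,2-dimethylchroman-8-ol
Conditions: LiPPh2 (0.5 M in THF, 2 equiv), THF, rt to 45 °C; then 1 M HCl
Reagents that add atoms: none
Why: This is an SN2 O-demethylation of an aryl methyl ether by the soft diphenylphosphide anion, which attacks only the unhindered OCH3 carbon, cannot displace at the tertiary C2–O bond of the chroman, and is far too weak a base to isomerise the allylarene to the conjugated propenylarene.

Step 3
Reactants: 5 6-allyl-2,2-dimethylchroman-8-ol; 6 prenyl bromide (1-bromo-3-methylbut-2-ene)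
Product: 7 6-allyl-2,2-dimethyl-8-(prenyloxy)chroman
Conditions: K2CO3, acetone, reflux
Reagents that add atoms: prenyl bromide (6), CC(C)=CCBr
Why: This is a Williamson ether synthesis in which the phenoxide of 5 displaces the primary allylic bromide by SN2 in a polar aprotic medium that favours O- over C-alkylation, leaving the allyl group and the chroman untouched.

Step 4
Reactants: 8 4-bromoresorcinol (4-bromobenzene-1,3-diol); 6 prenyl bromide
Product: 10 2-bromo-5-(prenyloxy)phenol, via disodium 4-bromobenzene-1,3-diolate 9 (not isolated)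
Conditions: NaH (2.2 equiv), DMF, 0 °C; then 6 (0.95 equiv), 0 °C to rt; then 1 M HCl
Reagents that add atoms: prenyl bromide (6), CC(C)=CCBr; sodium hydride, [Na+].[H-] (its sodium is held only by 9)
Why: This is a Williamson ether synthesis on the preformed dianion, where both OH groups are deprotonated so that nucleophilicity rather than acidity decides, and the more basic, unhindered phenoxide para to Br therefore takes the substoichiometric bromide ahead of the less basic, bromine-flanked phenoxide, with DMF favouring O-alkylation.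

Step 5
Reactants: 7 6-allyl-2,2-dimethyl-8-(prenyloxy)chroman; 11 9-BBN-H (9-borabicyclo[3.3.1]nonane); 10 2-bromo-5-(prenyloxy)phenol
Product: 13 2-{3-[2,2-dimethyl-8-(prenyloxy)chroman-6-yl]propyl}-5-(prenyloxy)phenol, via 9-{3-[2,2-dimethyl-8-(prenyloxy)chroman-6-yl]propyl}-9-borabicyclo[3.3.1]nonane 12 (not isolated)
Conditions: 11 (1.1 equiv), THF, 0 °C to rt; then 10, Pd(OAc)2 (3 mol %), SPhos (6 mol %), K3PO4 (3 M aq.), THF, 60 °C
Reagents that add atoms: 9-BBN-H (11), C1CC2CCCC(C1)B2 (its boron unit is held only by 12; 13 keeps one H from it)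
Why: This is a Brown hydroboration followed by a B-alkyl Suzuki–Miyaura coupling, in which 9-BBN adds anti-Markovnikov to the monosubstituted allyl alkene orders of magnitude faster than to the trisubstituted prenyl ether alkene, and the base-activated borane 12 transfers its primary alkyl group to the arylpalladium species from 10 (an electron-rich biarylphosphine tolerates the o-phenoxide) at 60 °C, far below any Claisen shift.

Step 6 (key step)
Reactants: 13 2-{3-[2,2-dimethyl-8-(prenyloxy)chroman-6-yl]propyl}-5-(prenyloxy)phenol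
Product: 18 kazinol D, via ring-A ortho-dienone 14 (not isolated), via ring-A-rearranged phenol 15 (not isolated), via ring-B ortho-dienone 16 (not isolated), via ring-B para-dienone 17 (not isolated)
Conditions: PhNEt2 (degassed, 0.05 M), 200 °C, sealed tube, Ar, 2–3 h
Reagents that add atoms: none
Why: Two aromatic Claisen rearrangements run in parallel and each ring offers the migrating C5 unit only one unstrained resting place, because in ring A the [3,3] shift to unhindered C5 (para blocked by the tether, C3 squeezed between two oxygens) gives dienone 14, which enolises to the 1,1-dimethylallyl phenol 15 (ortho-Claisen), whereas in ring B the only open ortho carbon C7 is flanked by the tether, so the crowded dienone 16 undergoes a second [3,3] shift (Cope) to C5 faster than it enolises and 17 tautomerises to the para-prenyl phenol (para-Claisen or Claisen–Cope, the known behaviour of aryl prenyl ethers with a flanked ortho position), while the basic solvent suppresses acid-catalysed cyclisation and the step is a pure isomerisation leaving no stereocentre in 18.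

## Compound list
1 | eugenol (4-allyl-2-methoxyphenol) | C=CCc1ccc(O)c(OC)c1 | starting material
2 | isoprene | C=CC(C)=C | starting material
3 | 4-allyl-2-methoxy-6-prenylphenol | C=CCc1cc(CC=C(C)C)c(O)c(OC)c1 | intermediate (not isolated)
4 | 6-allyl-8-methoxy-2,2-dimethylchroman | C=CCc1cc(OC)c2OC(C)(C)CCc2c1 | intermediate
5 | 6-allyl-2,2-dimethylchroman-8-ol | C=CCc1cc(O)c2OC(C)(C)CCc2c1 | intermediate
6 | prenyl bromide | CC(C)=CCBr | starting material
7 | 6-allyl-2,2-dimethyl-8-(prenyloxy)chroman | C=CCc1cc(OCC=C(C)C)c2OC(C)(C)CCc2c1 | intermediate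
8 | 4-bromoresorcinol | Oc1ccc(Br)c(O)c1 | starting material
9 | disodium 4-bromobenzene-1,3-diolate | [Na+].[Na+].[O-]c1ccc(Br)c([O-])c1 | intermediate (not isolated)
10 | 2-bromo-5-(prenyloxy)phenol | CC(C)=CCOc1ccc(Br)c(O)c1 | intermediate
11 | 9-BBN-H | C1CC2CCCC(C1)B2 | starting material (reagent)
12 | 9-{3-[2,2-dimethyl-8-(prenyloxy)chroman-6-yl]propyl}-9-BBN | CC(C)=CCOc1cc(CCCB2C3CCCC2CCC3)cc2CCC(C)(C)Oc12 | intermediate (not isolated)
13 | 2-{3-[2,2-dimethyl-8-(prenyloxy)chroman-6-yl]propyl}-5-(prenyloxy)phenol | CC(C)=CCOc1ccc(CCCc2cc(OCC=C(C)C)c3OC(C)(C)CCc3c2)c(O)c1 | intermediate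
14 | ring-A ortho-dienone: 6-(1,1-dimethylallyl)-3-hydroxy-4-(tether)cyclohexa-2,4-dienone, ring B still the prenyl ether (racemic, transient) | C=CC(C)(C)C1C=C(CCCc2cc(OCC=C(C)C)c3OC(C)(C)CCc3c2)C(O)=CC1=O | intermediate (not isolated)
15 | 4-(1,1-dimethylallyl)-6-{3-[2,2-dimethyl-8-(prenyloxy)chroman-6-yl]propyl}benzene-1,3-diol | C=CC(C)(C)c1cc(CCCc2cc(OCC=C(C)C)c3OC(C)(C)CCc3c2)c(O)cc1O | intermediate (not isolated)
16 | ring-B ortho-dienone: 7-(1,1-dimethylallyl)-2,2-dimethyl-3,4-dihydro-2H-chromen-8(7H)-one with the ring-A propyl tether at C6 (racemic, transient) | C=CC(C)(C)c1cc(CCCC2=CC3=C(OC(C)(C)CC3)C(=O)C2C(C)(C)C=C)c(O)cc1O | intermediate (not isolated)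
17 | ring-B para-dienone: 5-prenyl-2,2-dimethyl-3,4-dihydro-2H-chromen-8(5H)-one with the ring-A propyl tether at C6 (racemic, transient) | C=CC(C)(C)c1cc(CCCC2=CC(=O)C3=C(CCC(C)(C)O3)C2CC=C(C)C)c(O)cc1O | intermediate (not isolated)
18 | kazinol D (achiral) | C=CC(C)(C)c1cc(CCCc2cc(O)c3c(c2CC=C(C)C)CCC(C)(C)O3)c(O)cc1O | target

Total step count: 6. Longest linear sequence: 5 (steps 1, 2, 3, 5, 6).

## Three steps most likely to fail

**Step 6.**
- Risk: dienone 16 may enolise before the Cope shift and leave a 7-(1,1-dimethylallyl) isomer. Long heating may also cost prenyl groups or trigger an abnormal Claisen on ring A.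
- Fallback, from 4 back to 18: this drops the O-to-C transfer on ring B and installs that prenyl group by organometallic allylation.
- NBS in MeCN at 0 °C brominates 4 para to the methoxy group to give 6-allyl-5-bromo-8-methoxy-2,2-dimethylchroman F1.
- n-BuLi in THF at −78 °C converts it into (6-allyl-8-methoxy-2,2-dimethylchroman-5-yl)lithium F2. With CuBr·SMe2 (10 mol %) and 6, this gives 6-allyl-8-methoxy-2,2-dimethyl-5-prenylchroman F3.
- 11 adds to the allyl group alone to give 9-{3-[8-methoxy-2,2-dimethyl-5-prenylchroman-6-yl]propyl}-9-BBN F4.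
- F4 is coupled with 10 under the step 5 conditions to give 2-{3-[8-methoxy-2,2-dimethyl-5-prenylchroman-6-yl]propyl}-5-(prenyloxy)phenol F5.
- Heating in PhNEt2 now has to deliver only the ring-A ortho-Claisen. It runs through the ring-A ortho-dienone of F5 F6 to 8-O-methylkazinol D F7.
- NaSEt in DMF at 120 °C then cleaves the single methyl ether to give 18. The resorcinol ring sits as its inert bis-phenoxide, and the chroman C–O bond is tertiary.

**Step 1.**
- Risk: the cationic annulation may over-prenylate 4 at C5 or C7, attack para to OMe, or oligomerise isoprene.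
- Fallback, from 1 back to 4: this replaces cation chemistry with a regiospecific sigmatropic ortho-prenylation.
- 3-Chloro-3-methylbut-1-yne, DBU and catalytic CuCl2 in MeCN at 0 °C give 4-allyl-2-methoxy-1-(2-methylbut-3-yn-2-yloxy)benzene F8.
- Lindlar semihydrogenation with quinoline, stopped at 1 equiv H2, gives 4-allyl-2-methoxy-1-(2-methylbut-3-en-2-yloxy)benzene F9.
- In xylene at 130 °C the [3,3] shift can only reach the one free ortho carbon. It passes through 4-allyl-2-methoxy-6-prenylcyclohexa-2,4-dienone F10 to 3, which is now isolated.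
- Amberlyst-15 in CH2Cl2 at rt closes 3 to 4.

**Step 4.**
- Risk: the two phenoxides of 9 may not differ enough, which would give both mono-ethers, the bis-ether and some C-prenylation.
- Fallback, from 8 back to 13: this postpones the differentiation until bromine has been replaced by the tether, when acidity and sterics both favour the 4-OH.
- Ac2O and pyridine give 4-bromo-1,3-phenylene diacetate F11.
- Coupling with 12 under the step 5 conditions gives 4-{3-[2,2-dimethyl-8-(prenyloxy)chroman-6-yl]propyl}-1,3-phenylene diacetate F12.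
- F12 is methanolysed without isolation (catalytic K2CO3, MeOH) to 4-{3-[2,2-dimethyl-8-(prenyloxy)chroman-6-yl]propyl}benzene-1,3-diol F13.
- 6 (1.0 equiv) and K2CO3 in acetone then alkylate the unhindered OH para to the tether and give 13.

Further compounds
F1 | step 6 | 6-allyl-5-bromo-8-methoxy-2,2-dimethylchroman | C=CCc1cc(OC)c2OC(C)(C)CCc2c1Br
F2 | step 6 | (6-allyl-8-methoxy-2,2-dimethylchroman-5-yl)lithium | [Li]c1c(CC=C)cc(OC)c2OC(C)(C)CCc12
F3 | step 6 | 6-allyl-8-methoxy-2,2-dimethyl-5-prenylchroman | C=CCc1cc(OC)c2OC(C)(C)CCc2c1CC=C(C)C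
F4 | step 6 | 9-{3-[8-methoxy-2,2-dimethyl-5-prenylchroman-6-yl]propyl}-9-BBN | COc1cc(CCCB2C3CCCC2CCC3)c(CC=C(C)C)c2CCC(C)(C)Oc12
F5 | step 6 | 2-{3-[8-methoxy-2,2-dimethyl-5-prenylchroman-6-yl]propyl}-5-(prenyloxy)phenol | CC(C)=CCOc1ccc(CCCc2cc(OC)c3OC(C)(C)CCc3c2CC=C(C)C)c(O)c1
F6 | step 6 | ring-A ortho-dienone of F5 (racemic, transient) | C=CC(C)(C)C1C=C(CCCc2cc(OC)c3OC(C)(C)CCc3c2CC=C(C)C)C(O)=CC1=O
F7 | step 6 | 8-O-methylkazinol D | C=CC(C)(C)c1cc(CCCc2cc(OC)c3OC(C)(C)CCc3c2CC=C(C)C)c(O)cc1O
F8 | step 1 | 4-allyl-2-methoxy-1-(2-methylbut-3-yn-2-yloxy)benzene | C#CC(C)(C)Oc1ccc(CC=C)cc1OC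
F9 | step 1 | 4-allyl-2-methoxy-1-(2-methylbut-3-en-2-yloxy)benzene | C=CC(C)(C)Oc1ccc(CC=C)cc1OC
F10 | step 1 | 4-allyl-2-methoxy-6-prenylcyclohexa-2,4-dienone (racemic, transient) | O=C1C(OC)=CC(CC=C)=CC1CC=C(C)C
F11 | step 4 | 4-bromo-1,3-phenylene diacetate | CC(=O)Oc1ccc(Br)c(OC(C)=O)c1
F12 | step 4 | 4-{3-[2,2-dimethyl-8-(prenyloxy)chroman-6-yl]propyl}-1,3-phenylene diacetate | CC(=O)Oc1ccc(CCCc2cc(OCC=C(C)C)c3OC(C)(C)CCc3c2)c(OC(C)=O)c1
F13 | step 4 | 4-{3-[2,2-dimethyl-8-(prenyloxy)chroman-6-yl]propyl}benzene-1,3-diol | Oc1ccc(CCCc2cc(OCC=C(C)C)c3OC(C)(C)CCc3c2)c(O)c1
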